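The C9–C10 bond of ring B is the disconnection on which the route rests. In ring A, C10 lies para to the C3 oxygen and already carries its methyl group, so ring A can be a 2,4-dimethylphenol with a chain at C5 that holds the C7 stereocentre, its isopropenyl group and a primary mesylate at C9. In one operation the phenolate para carbon displaces the mesylate: ring B closes, the quaternary stereocentre C10 forms under control of C7, and ring A is dearomatised to a 1,4-dien-3-one that keeps the C3 oxygen and C4 methyl for the later diol, while the isopropenyl group becomes the acrylate. C7 itself comes from an oxazolidinone-directed alkylation.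

Key step: step 13

Remark: eudesmane numbering (C1–C15) is used throughout, also for the matching atoms of the open-chain precursors; pent-4-enoyl chloride and (S)-4-benzyl-1,3-oxazolidin-2-one are taken as purchased.

Step 1
Reactants: 1 2,6-dimethylbenzoic acid
Product: 2 3-bromo-2,6-dimethylbenzoic acid
Conditions: Br2 (1.05 equiv), AcOH, 20 °C
Reagents that add atoms: bromine, BrBr
Why: Electrophilic aromatic bromination should go to C3 only, because this position is ortho to one methyl, para to the other and meta to the carboxyl group, so all three substituents direct to it.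

Step 2
Reactants: 2 3-bromo-2,6-dimethylbenzoic acid
Product: 3 3-hydroxy-2,6-dimethylbenzoic acid
Conditions: Pd2(dba)3 (cat.), tBuXPhos (cat.), KOH, 1,4-dioxane–H2O, 100 °C; then aq. HCl
Reagents that add atoms: potassium hydroxide, [K+].[OH-]
Why: Palladium-catalysed hydroxylation of an aryl bromide (C–O cross-coupling with hydroxide) tolerates one ortho methyl group and a carboxylate, and the bulky biarylphosphine favours C–O reductive elimination.

Step 3
Reactants: 3 3-hydroxy-2,6-dimethylbenzoic acid
Product: 5 2,6-dimethyl-3-(triisopropylsilyloxy)benzoic acid, via bis-silylated ester 4 (not isolated)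
Conditions: iPr3SiCl (2.3 equiv), imidazole, DMF, 20 °C; then 1 M HCl, THF, 20 °C
Reagents that add atoms: chlorotriisopropylsilane, CC(C)[Si](Cl)(C(C)C)C(C)C
Why: Imidazole-mediated silylation covers both the phenol and the acid, and the silyl ester is far more labile to aqueous acid than the aryl silyl ether, so only the phenol stays protected.

Step 4
Reactants: 5 2,6-dimethyl-3-(triisopropylsilyloxy)benzoic acid
Product: 6 [2,6-dimethyl-3-(triisopropylsilyloxy)phenyl]methanol
Conditions: BH3·SMe2, THF, 65 °C; MeOH quench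
Reagents that add atoms: none
Why: Borane reduction is selective for the carboxylic acid, copes with the two ortho methyl groups because the reductant is small and electrophilic, and leaves the aryl silyl ether intact.

Step 5
Reactants: 6 [2,6-dimethyl-3-(triisopropylsilyloxy)phenyl]methanol
Product: 7 [3-(bromomethyl)-2,4-dimethylphenoxy]triisopropylsilane
Conditions: CBr4, PPh3, CH2Cl2, 0 °C
Reagents that add atoms: tetrabromomethane, BrC(Br)(Br)Br
Why: The Appel reaction converts the benzylic alcohol into the bromide under neutral conditions that do not touch the silyl ether.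

Step 6
Reactants: 8 (S)-4-benzyl-1,3-oxazolidin-2-one; 9 pent-4-enoyl chloride
Product: 10 (S)-4-benzyl-3-(pent-4-enoyl)-1,3-oxazolidin-2-one
Conditions: Et3N, DMAP (cat.), CH2Cl2, 0 → 20 °C
Reagents that add atoms: none
Why: N-Acylation of the oxazolidinone by the acid chloride under acyl-transfer catalysis is a standard way to load the auxiliary and touches no stereocentre.

Step 7
Reactants: 10 (S)-4-benzyl-3-(pent-4-enoyl)-1,3-oxazolidin-2-one; 7 [3-(bromomethyl)-2,4-dimethylphenoxy]triisopropylsilane
Product: 12 (4S)-4-benzyl-3-[(2R)-2-{[2,6-dimethyl-3-(triisopropylsilyloxy)phenyl]methyl}pent-4-enoyl]-1,3-oxazolidin-2-one, via sodium enolate 11 (not isolated)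
Conditions: NaN(SiMe3)2, THF, −78 °C; then 7, −78 → −30 °C
Reagents that add atoms: none
Why: Evans alkylation: the chelated (Z)-enolate is attacked by the reactive benzylic bromide on the face opposite the benzyl group of the auxiliary, which sets C7 (the 2R centre of the acyl chain).

Step 8
Reactants: 12 (4S)-4-benzyl-3-[(2R)-2-{[2,6-dimethyl-3-(triisopropylsilyloxy)phenyl]methyl}pent-4-enoyl]-1,3-oxazolidin-2-one
Product: 15 (3S)-3-{[2,6-dimethyl-3-(triisopropylsilyloxy)phenyl]methyl}oxolan-2-one, via ozonide 13 (not isolated), via hydroxy imide 14 (not isolated)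
Conditions: O3, CH2Cl2, −78 °C (stopped at first excess); then NaBH4, MeOH, −78 → 20 °C
Reagents that add atoms: ozone, [O-][O+]=O
Why: Ozonolysis with reductive work-up shortens the allyl group to CH2CH2O−, and this γ-alkoxide should close onto the activated imide carbonyl (lactonisation, 5-exo-trig) faster than borohydride attacks the imide, releasing the auxiliary without touching C7.

Step 9
Reactants: 15 (3S)-3-{[2,6-dimethyl-3-(triisopropylsilyloxy)phenyl]methyl}oxolan-2-one
Product: 17 (3S)-3-{[2,6-dimethyl-3-(triisopropylsilyloxy)phenyl]methyl}-5-hydroxypentan-2-one, via lithium hemiketal 16 (not isolated)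
Conditions: MeLi (1.05 equiv), THF, −78 °C; AcOH quench at −78 °C
Reagents that add atoms: methyllithium, [Li]C
Why: Mono-addition of an organolithium to a lactone stops at the lithium hemiketal, which is stable at −78 °C and collapses to the hydroxy methyl ketone only on protonation, so a second addition should be avoided.

Step 10
Reactants: 17 (3S)-3-{[2,6-dimethyl-3-(triisopropylsilyloxy)phenyl]methyl}-5-hydroxypentan-2-one
Product: 18 (3S)-3-{[2,6-dimethyl-3-(triisopropylsilyloxy)phenyl]methyl}-4-methylpent-4-en-1-ol
Conditions: Zn, CH2Br2, TiCl4 (pre-formed reagent in THF, excess), CH2Cl2, 0 → 20 °C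
Reagents that add atoms: dibromomethane, BrCBr
Why: Lombardo methylenation is non-basic, so the C7 centre next to the ketone should not epimerise, and the reagent tolerates a free hydroxyl when used in excess.

Step 11
Reactants: 18 (3S)-3-{[2,6-dimethyl-3-(triisopropylsilyloxy)phenyl]methyl}-4-methylpent-4-en-1-ol
Product: 19 (3S)-3-{[2,6-dimethyl-3-(triisopropylsilyloxy)phenyl]methyl}-4-methylpent-4-en-1-yl methanesulfonate
Conditions: MsCl, Et3N, CH2Cl2, 0 °C
Reagents that add atoms: methanesulfonyl chloride, CS(=O)(=O)Cl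
Why: Sulfonylation of the unhindered primary alcohol is fast and clean while the phenol is still silylated, so only C9 is activated.

Step 12
Reactants: 19 (3S)-3-{[2,6-dimethyl-3-(triisopropylsilyloxy)phenyl]methyl}-4-methylpent-4-en-1-yl methanesulfonate
Product: 20 (3S)-3-[(3-hydroxy-2,6-dimethylphenyl)methyl]-4-methylpent-4-en-1-yl methanesulfonate
Conditions: Bu4NF (1.1 equiv), AcOH (1.5 equiv), THF, 0 °C
Reagents that add atoms: none
Why: Fluoride cleaves the aryl silyl ether within minutes, and the acetic acid buffer keeps the phenol protonated, so the mesylate should survive and no premature ring closure occurs.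

Step 13
Reactants: 20 (3S)-3-[(3-hydroxy-2,6-dimethylphenyl)methyl]-4-methylpent-4-en-1-yl methanesulfonate
Product: 22 eudesma-1,4,11-trien-3-one (7αH/10β-methyl), via potassium phenolate 21 (not isolated)
Conditions: KOtBu (1.05 equiv), tBuOH, 0.005 M, 80 °C
Reagents that add atoms: none
Why: Deprotonation gives potassium phenolate 21, whose oxygen cannot reach C9 through the meta-attached tether, so the para carbon C10 attacks the primary mesylate in an SN2 displacement, and because C10 carries a methyl group the product cannot re-aromatise and stays as the cross-conjugated dienone. The closest known reaction type is the base-mediated intramolecular para-C-alkylation of phenols that gives 4,4-disubstituted cyclohexa-2,5-dienones, here in its ring-fused (Ar2-6) form. Ring B is closed in the 6-exo-tet mode. The new stereocentre C10 is controlled by C7 through a chair-like transition state in which the isopropenyl group is equatorial, C9 approaches the α face and the C10 methyl ends up β, cis to the side chain. The step needs para (C10) rather than ortho (C4) C-alkylation and ring closure rather than elimination or intermolecular O-alkylation: C10 carries the larger phenolate coefficient and is flanked only by C5 and a CH, whereas C4 sits next to the solvated O–K unit, one equivalent of base leaves no free alkoxide for E2, and high dilution suppresses oligomers.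

Step 14
Reactants: 22 eudesma-1,4,11-trien-3-one (7αH/10β-methyl)
Product: 23 eudesma-4,11-dien-3-one (α-cyperone)
Conditions: [(Ph3P)CuH]6 (0.4 equiv), toluene, H2O (5 equiv), 20 °C
Reagents that add atoms: none
Why: Conjugate reduction with the Stryker reagent delivers hydride to the unsubstituted β-carbon C1 and not to the fully substituted β-carbon C5, and it ignores the isolated isopropenyl alkene, so only C1=C2 is saturated.

Step 15
Reactants: 23 eudesma-4,11-dien-3-one (α-cyperone)
Product: 24 12-hydroxyeudesma-4,11(13)-dien-3-one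
Conditions: SeO2 (0.5 equiv), tBuOOH (3 equiv), CH2Cl2, 0 → 20 °C
Reagents that add atoms: selenium dioxide, O=[Se]=O; tert-butyl hydroperoxide, CC(C)(C)OO
Why: Allylic oxidation by SeO2 (ene reaction, then 2,3-sigmatropic shift) should hydroxylate the methyl of the electron-rich isopropenyl group in preference to the ring methine and the electron-poor enone, and any enal formed converges in step 16.

Step 16
Reactants: 24 12-hydroxyeudesma-4,11(13)-dien-3-one
Product: 26 3-oxoeudesma-4,11(13)-dien-12-oic acid, via enal 25 (not isolated)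
Conditions: MnO2, CH2Cl2, 20 °C; filter; then NaClO2, NaH2PO4, 2-methyl-2-butene, tBuOH–H2O, 0 → 20 °C
Reagents that add atoms: sodium chlorite, [Na+].[O-]Cl=O
Why: MnO2 oxidises only the allylic alcohol, and the Pinnick oxidation takes the resulting 2-substituted acrolein to the acrylic acid without touching the alkenes, because the hypochlorite by-product is scavenged.

Step 17
Reactants: 26 3-oxoeudesma-4,11(13)-dien-12-oic acid
Product: 27 methyl 3-oxoeudesma-4,11(13)-dien-12-oate
Conditions: Me3SiCHN2, MeOH–toluene, 0 °C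
Reagents that add atoms: (trimethylsilyl)diazomethane, C[Si](C)(C)C=[N+]=[N-]
Why: O-Methylation of the carboxylic acid with a diazoalkane is neutral and base-free, so the acrylate is not exposed to nucleophiles.

Step 18
Reactants: 27 methyl 3-oxoeudesma-4,11(13)-dien-12-oate
Product: 28 methyl 3β-hydroxyeudesma-4,11(13)-dien-12-oate
Conditions: CeCl3·7H2O, NaBH4, MeOH, −78 → −40 °C
Reagents that add atoms: none
Why: Luche reduction gives 1,2-reduction of the enone only, with hydride adding to C3 from the α face as is usual for 10β-methyl 4-en-3-ones, which sets the pseudo-equatorial 3β-alcohol, and at low temperature the acrylate ester should not be reduced.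

Step 19
Reactants: 28 methyl 3β-hydroxyeudesma-4,11(13)-dien-12-oate
Product: 29 methyl 4β,5β-epoxy-3β-hydroxyeudesm-11(13)-en-12-oate
Conditions: VO(acac)2 (5 mol %), tBuOOH (decane), toluene, 20 °C
Reagents that add atoms: tert-butyl hydroperoxide, CC(C)(C)OO
Why: Vanadium-catalysed hydroxyl-directed epoxidation delivers oxygen to the C4=C5 bond from the face of the 3β-alkoxide, which sets C4 and C5 as the β-epoxide, and the electron-poor acrylate alkene is inert.

Step 20
Reactants: 29 methyl 4β,5β-epoxy-3β-hydroxyeudesm-11(13)-en-12-oate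
Product: 30 methyl 3β,4β-dihydroxyeudesma-5,11(13)-dien-12-oate
Conditions: Ti(OiPr)4 (2 equiv), CH2Cl2, 20 → 40 °C; aq. tartaric acid work-up
Reagents that add atoms: none
Why: In the Ti(OiPr)4-mediated rearrangement of 2,3-epoxy alcohols to ene-diols, titanium bridges the 3β-alkoxide and the cis epoxide oxygen and weakens the distal C5–O bond, and the only hydrogen that can then be lost is at C6 (C4 and C10 carry none), so the 5-ene forms with the C4–O bond and hence the 4β-hydroxyl intact.

Step 21
Reactants: 30 methyl 3β,4β-dihydroxyeudesma-5,11(13)-dien-12-oate; 31 angelic acid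
Product: 33 methyl 3β-angeloyloxy-4β-hydroxyeudesma-5,11(13)-dien-12-oate, via mixed anhydride 32 (not isolated)
Conditions: 31, 2,4,6-trichlorobenzoyl chloride, Et3N, toluene, 20 °C; then 30, 75 °C
Reagents that add atoms: none
Why: Yamaguchi-type esterification through the trichlorobenzoyl mixed anhydride, run without DMAP, should acylate the secondary 3β-hydroxyl and not the tertiary 4β-hydroxyl and should keep the (Z)-geometry of the angelate.

Compound list

1 | 2,6-dimethylbenzoic acid | Cc1cccc(C)c1C(=O)O | starting material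
2 | 3-bromo-2,6-dimethylbenzoic acid | Cc1ccc(Br)c(C)c1C(=O)O | intermediate
3 | 3-hydroxy-2,6-dimethylbenzoic acid | Cc1ccc(O)c(C)c1C(=O)O | intermediate
4 | triisopropylsilyl 2,6-dimethyl-3-(triisopropylsilyloxy)benzoate | Cc1ccc(O[Si](C(C)C)(C(C)C)C(C)C)c(C)c1C(=O)O[Si](C(C)C)(C(C)C)C(C)C | intermediate (not isolated)
5 | 2,6-dimethyl-3-(triisopropylsilyloxy)benzoic acid | Cc1ccc(O[Si](C(C)C)(C(C)C)C(C)C)c(C)c1C(=O)O | intermediate
6 | [2,6-dimethyl-3-(triisopropylsilyloxy)phenyl]methanol | Cc1ccc(O[Si](C(C)C)(C(C)C)C(C)C)c(C)c1CO | intermediate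
7 | [3-(bromomethyl)-2,4-dimethylphenoxy]triisopropylsilane | Cc1ccc(O[Si](C(C)C)(C(C)C)C(C)C)c(C)c1CBr | intermediate
8 | (S)-4-benzyl-1,3-oxazolidin-2-one | O=C1N[C@@H](Cc2ccccc2)CO1 | starting material
9 | pent-4-enoyl chloride | C=CCCC(=O)Cl | starting material
10 | (S)-4-benzyl-3-(pent-4-enoyl)-1,3-oxazolidin-2-one | C=CCCC(=O)N1C(=O)OC[C@@H]1Cc1ccccc1 | intermediate
11 | sodium (Z)-enolate of 10 | [Na+].C=CC/C=C(\[O-])N1C(=O)OC[C@@H]1Cc1ccccc1 | intermediate (not isolated)
12 | (4S)-4-benzyl-3-[(2R)-2-{[2,6-dimethyl-3-(triisopropylsilyloxy)phenyl]methyl}pent-4-enoyl]-1,3-oxazolidin-2-one | C=CC[C@H](Cc1c(C)ccc(O[Si](C(C)C)(C(C)C)C(C)C)c1C)C(=O)N1C(=O)OC[C@@H]1Cc1ccccc1 | intermediate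
13 | ozonide (1,2,4-trioxolane) of the terminal alkene of 12, mixture at the new acetal carbon | O1OC(C[C@H](Cc2c(C)ccc(O[Si](C(C)C)(C(C)C)C(C)C)c2C)C(=O)N2C(=O)OC[C@@H]2Cc2ccccc2)OC1 | intermediate (not isolated)
14 | (4S)-4-benzyl-3-[(2S)-2-{[2,6-dimethyl-3-(triisopropylsilyloxy)phenyl]methyl}-4-hydroxybutanoyl]-1,3-oxazolidin-2-one | OCC[C@H](Cc1c(C)ccc(O[Si](C(C)C)(C(C)C)C(C)C)c1C)C(=O)N1C(=O)OC[C@@H]1Cc1ccccc1 | intermediate (not isolated)
15 | (3S)-3-{[2,6-dimethyl-3-(triisopropylsilyloxy)phenyl]methyl}oxolan-2-one | O=C1OCC[C@@H]1Cc1c(C)ccc(O[Si](C(C)C)(C(C)C)C(C)C)c1C | intermediate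
16 | lithium (3S)-3-{[2,6-dimethyl-3-(triisopropylsilyloxy)phenyl]methyl}-2-methyloxolan-2-olate, mixture at C2 | [Li+].[O-]C1(C)OCC[C@@H]1Cc1c(C)ccc(O[Si](C(C)C)(C(C)C)C(C)C)c1C | intermediate (not isolated)
17 | (3S)-3-{[2,6-dimethyl-3-(triisopropylsilyloxy)phenyl]methyl}-5-hydroxypentan-2-one | CC(=O)[C@H](CCO)Cc1c(C)ccc(O[Si](C(C)C)(C(C)C)C(C)C)c1C | intermediate
18 | (3S)-3-{[2,6-dimethyl-3-(triisopropylsilyloxy)phenyl]methyl}-4-methylpent-4-en-1-ol | CC(=C)[C@H](CCO)Cc1c(C)ccc(O[Si](C(C)C)(C(C)C)C(C)C)c1C | intermediate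
19 | (3S)-3-{[2,6-dimethyl-3-(triisopropylsilyloxy)phenyl]methyl}-4-methylpent-4-en-1-yl methanesulfonate | CC(=C)[C@H](CCOS(C)(=O)=O)Cc1c(C)ccc(O[Si](C(C)C)(C(C)C)C(C)C)c1C | intermediate
20 | (3S)-3-[(3-hydroxy-2,6-dimethylphenyl)methyl]-4-methylpent-4-en-1-yl methanesulfonate, i.e. 2,4-dimethyl-3-[(2S)-2-isopropenyl-4-(mesyloxy)butyl]phenol | CC(=C)[C@H](CCOS(C)(=O)=O)Cc1c(C)ccc(O)c1C | intermediate
21 | potassium phenolate of 20 | [K+].CC(=C)[C@H](CCOS(C)(=O)=O)Cc1c(C)ccc([O-])c1C | intermediate (not isolated)
22 | eudesma-1,4,11-trien-3-one, 7αH, 10β-methyl; (4aS,7R)-1,4a-dimethyl-7-(prop-1-en-2-yl)-5,6,7,8-tetrahydronaphthalen-2(4aH)-one | CC(=C)[C@H]1CC2=C(C)C(=O)C=C[C@]2(C)CC1 | intermediate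
23 | eudesma-4,11-dien-3-one (α-cyperone), 7αH, 10β-methyl | CC(=C)[C@H]1CC2=C(C)C(=O)CC[C@]2(C)CC1 | intermediate
24 | 12-hydroxyeudesma-4,11(13)-dien-3-one, 7αH, 10β-methyl | C=C(CO)[C@H]1CC2=C(C)C(=O)CC[C@]2(C)CC1 | intermediate
25 | 3-oxoeudesma-4,11(13)-dien-12-al, 7αH, 10β-methyl | C=C(C=O)[C@H]1CC2=C(C)C(=O)CC[C@]2(C)CC1 | intermediate (not isolated)
26 | 3-oxoeudesma-4,11(13)-dien-12-oic acid, 7αH, 10β-methyl | C=C(C(=O)O)[C@H]1CC2=C(C)C(=O)CC[C@]2(C)CC1 | intermediate
27 | methyl 3-oxoeudesma-4,11(13)-dien-12-oate, 7αH, 10β-methyl | C=C(C(=O)OC)[C@H]1CC2=C(C)C(=O)CC[C@]2(C)CC1 | intermediate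
28 | methyl 3β-hydroxyeudesma-4,11(13)-dien-12-oate, 7αH, 10β-methyl | C=C(C(=O)OC)[C@H]1CC2=C(C)[C@@H](O)CC[C@]2(C)CC1 | intermediate
29 | methyl 4β,5β-epoxy-3β-hydroxyeudesm-11(13)-en-12-oate, 4α-methyl, 7αH, 10β-methyl | C=C(C(=O)OC)[C@H]1C[C@]23O[C@@]2(C)[C@@H](O)CC[C@]3(C)CC1 | intermediate
30 | methyl 3β,4β-dihydroxyeudesma-5,11(13)-dien-12-oate, 4α-methyl, 7αH, 10β-methyl | C=C(C(=O)OC)[C@H]1C=C2[C@](C)(CC[C@H](O)[C@]2(C)O)CC1 | intermediate
31 | angelic acid, (Z)-2-methylbut-2-enoic acid | C/C=C(/C)C(=O)O | starting material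
32 | (Z)-2-methylbut-2-enoic 2,4,6-trichlorobenzoic anhydride | C/C=C(/C)C(=O)OC(=O)c1c(Cl)cc(Cl)cc1Cl | intermediate (not isolated)
33 | methyl 3β-[(Z)-2-methylbut-2-enoyloxy]-4β-hydroxyeudesma-5,11(13)-dien-12-oate, 4α-methyl, 7αH, 10β-methyl (CNP0283268.1) | C=C(C(=O)OC)[C@H]1C=C2[C@](C)(CC[C@H](OC(=O)/C(C)=C\C)[C@]2(C)O)CC1 | target

Total step count: 21. Longest linear sequence: 20 steps (from 1 through steps 1–5 and 7–21; step 6 lies on the short branch from 8 and 9).

Steps most likely to fail

Step 13. The ring closure may suffer from poor facial selectivity at C10, because the isopropenyl group is only a modest conformational anchor for the chair-like transition state, and from some ortho C-alkylation at C4. The fallback carries the isopropenyl group through the ring closure in a bulkier, masked form and releases it afterwards. It sets out from hydroxy ketone 17. Me3SiCH2MgCl with anhydrous CeCl3 in THF (−78 → 0 °C) should add to the ketone without enolisation and give the β-hydroxysilane (3S)-3-{[2,6-dimethyl-3-(triisopropylsilyloxy)phenyl]methyl}-4-methyl-5-(trimethylsilyl)pentane-1,4-diol F1 as a mixture at C11, which is of no consequence. Mesylation of the primary hydroxyl (MsCl, Et3N, 0 °C) gives the mesylate F2, and buffered Bu4NF/AcOH releases the phenol F3 without touching the C–Si bond. KOtBu (1.05 equiv) in dilute tBuOH then closes ring B to 11-hydroxy-13-(trimethylsilyl)eudesma-1,4-dien-3-one F4; its fully substituted C11 should hold the equatorial position far more firmly than an isopropenyl group. Peterson elimination (BF3·OEt2, CH2Cl2, −20 °C) can only form the C11=C13 bond, and the fallback comes back to the route at dienone 22. Premature elimination during the ring closure would merely give the main-route substrate.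

Step 20. The rearrangement may go astray through cleavage of the C4–O instead of the C5–O bond (giving the 4(15)-en-5-ol), through a 1,2-shift at the electron-poor C5, or through exchange of the methyl ester with isopropoxide. The fallback replaces chelation control by a silyl-triflate-promoted opening and sets out from epoxy alcohol 29. Me3SiOTf and 2,6-lutidine (toluene, −78 → 0 °C) should first silylate O3 and then ionise the C5–O bond, which lies away from the electron-withdrawing C3 oxygen, with loss of H6 to give methyl 3β,4β-bis(trimethylsilyloxy)eudesma-5,11(13)-dien-12-oate F5. HF·pyridine (THF, 0 °C) removes both silyl groups, and the fallback comes back to the route at diol 30.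

Step 15. The allylic oxidation may attack the wrong site (the ring methine C7–H, or the position next to the ketone with return to the dienone) or over-oxidise. The fallback functionalises the isopropenyl group by ene-type chlorination and substitution and sets out from α-cyperone 23. NaOCl with CeCl3·7H2O (CH2Cl2–H2O, 0 °C) should chlorinate the methyl of the isopropenyl group to give 12-chloroeudesma-4,11(13)-dien-3-one F6. KOAc in DMF (60 °C) displaces chloride to give 12-acetoxyeudesma-4,11(13)-dien-3-one F7, and K2CO3 in MeOH (0 °C) cleaves the acetate, so the fallback comes back to the route at alcohol 24.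

Further compounds

F1 | step 13 | (3S)-3-{[2,6-dimethyl-3-(triisopropylsilyloxy)phenyl]methyl}-4-methyl-5-(trimethylsilyl)pentane-1,4-diol, mixture at C4 | CC(O)(C[Si](C)(C)C)[C@H](CCO)Cc1c(C)ccc(O[Si](C(C)C)(C(C)C)C(C)C)c1C
F2 | step 13 | (3S)-3-{[2,6-dimethyl-3-(triisopropylsilyloxy)phenyl]methyl}-4-hydroxy-4-methyl-5-(trimethylsilyl)pentyl methanesulfonate | CC(O)(C[Si](C)(C)C)[C@H](CCOS(C)(=O)=O)Cc1c(C)ccc(O[Si](C(C)C)(C(C)C)C(C)C)c1C
F3 | step 13 | (3S)-4-hydroxy-3-[(3-hydroxy-2,6-dimethylphenyl)methyl]-4-methyl-5-(trimethylsilyl)pentyl methanesulfonate | CC(O)(C[Si](C)(C)C)[C@H](CCOS(C)(=O)=O)Cc1c(C)ccc(O)c1C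
F4 | step 13 | 11-hydroxy-13-(trimethylsilyl)eudesma-1,4-dien-3-one, 7αH, 10β-methyl, mixture at C11 | CC(O)(C[Si](C)(C)C)[C@H]1CC2=C(C)C(=O)C=C[C@]2(C)CC1
F5 | step 20 | methyl 3β,4β-bis(trimethylsilyloxy)eudesma-5,11(13)-dien-12-oate | C=C(C(=O)OC)[C@H]1C=C2[C@](C)(CC[C@H](O[Si](C)(C)C)[C@]2(C)O[Si](C)(C)C)CC1
F6 | step 15 | 12-chloroeudesma-4,11(13)-dien-3-one | C=C(CCl)[C@H]1CC2=C(C)C(=O)CC[C@]2(C)CC1
F7 | step 15 | 12-acetoxyeudesma-4,11(13)-dien-3-one | C=C(COC(C)=O)[C@H]1CC2=C(C)C(=O)CC[C@]2(C)CC1
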